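**Retrosynthetic overview**
1. Numbering: ring A (the methoxy ring) is C1(=O), C2(OMe), C3(Me), C4(=O), C5(OH), C6(chain); ring B is the same with OH at C2'. The last disconnection is three O–tBu bonds (C5–O, C2'–O, C5'–O), so only the ring A methyl ether is permanent.
2. Key disconnection, made in both rings at once: the C4–C5 bond (and C4'–C5'), carbonyl carbon to oxygen-bearing carbon, by thermal 4π opening/6π closure of a bis[4-hydroxy-4-(2-tert-butoxyvinyl)cyclobutenone]. Both six-membered rings form in this one operation; no ring of the target exists before it.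
3. Enabling feature: in each ring the para carbonyl carbons C1 and C4 flank a C2(O-alkyl)=C3(Me) unit, which are the four carbons of a squarate-derived cyclobutenone with C4 as the latent ketene carbon, and C5(O)–C6(chain) is a 2-alkoxyvinyl unit. C4 and C5 are both oxygenated, a like-polarity pair that a ketene/enol-ether electrocyclisation joins without charge matching.
4. The bis-cyclobutenone comes from three components: a C17 α,ω-bis(vinyllithium) and two cyclobutenediones that differ only in the alkoxy group (OMe for ring A, OtBu for ring B). This is where the rings are differentiated, and it is the one non-selective event of the route.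
5. The C17 bis(2-bromo enol ether) comes from 1,11-dibromoundecane and two γ-metalated allyl tert-butyl ethers (thirteen CH2 between the vinyl carbons), followed by bromination/dehydrobromination.

Key step: step 6

Assumption: the target has no stereocentre; the carbinol centres of 8, 9, 12, 13 and 16 are formed without control (mixtures, left undefined in the SMILES) and, like the enol-ether geometries, are erased in step 6.

**Step 1**
Reactants: 1 1,11-dibromoundecane; 2 allyl tert-butyl ether
Product: 4 (1Z,16Z)-1,17-di-tert-butoxyheptadeca-1,16-diene, via lithiated allyl tert-butyl ether 3 (not isolated)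
Conditions: 2 (2.3 equiv), sec-BuLi (2.2 equiv), THF, −65 °C; then 1 (1.0 equiv), −65 °C to 0 °C
Reagents that add atoms: none
Why: sec-BuLi removes an allylic proton next to oxygen to give the oxygen-chelated oxyallyllithium 3, which primary bromides alkylate mainly at the γ-carbon (metalated allyl ether as homoenolate equivalent), so twofold γ-alkylation of 1 should give the bis[(Z)-enol ether] 4 with thirteen methylenes between the vinyl carbons; no stereocentre is formed.

**Step 2**
Reactants: 4 (1Z,16Z)-1,17-di-tert-butoxyheptadeca-1,16-diene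
Product: 6 (1Z,16Z)-2,16-dibromo-1,17-di-tert-butoxyheptadeca-1,16-diene, via tetrabromide 5 (not isolated)
Conditions: Br2 (2.0 equiv), CH2Cl2, −78 °C; then DBU (2.4 equiv), −78 °C to rt
Reagents that add atoms: bromine, BrBr
Why: Bromine adds to each enol ether to give the α,β-dibromo ether 5, and amine-induced loss of HBr through the oxocarbenium ion (the classical bromination–dehydrobromination route to β-bromovinyl ethers) should give the 2-bromo enol ether with bromine cis to tert-butoxy, low temperature and immediate base treatment keeping the tert-butyl ether intact.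

**Step 3**
Reactants: 7 dimethyl squarate
Product: 10 3-methoxy-4-methylcyclobut-3-ene-1,2-dione, via lithium alkoxide adduct 8 (not isolated), via trifluoroacetate 9 (not isolated)
Conditions: MeLi (1.05 equiv), THF, −78 °C; then (CF3CO)2O (1.2 equiv), −78 °C; aq. NaHCO3
Reagents that add atoms: methyllithium, [Li]C; water, O
Why: Methyllithium adds once to a squarate carbonyl, the alkoxide 8 is trapped as trifluoroacetate 9, and hydrolytic allylic transposition on work-up expels methanol (the established one-pot conversion of dialkyl squarates into 3-alkoxy-4-alkylcyclobutenediones) to give 10.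

**Step 4**
Reactants: 11 di-tert-butyl squarate
Product: 14 3-tert-butoxy-4-methylcyclobut-3-ene-1,2-dione, via lithium alkoxide adduct 12 (not isolated), via trifluoroacetate 13 (not isolated)
Conditions: MeLi (1.05 equiv), THF, −78 °C; then (CF3CO)2O (1.2 equiv), −78 °C; cold aq. NaHCO3
Reagents that add atoms: methyllithium, [Li]C; water, O
Why: The same addition/trifluoroacetylation/transposition sequence as in step 3 should give the tert-butoxy dione, with loss of tert-butanol and a cold basic quench protecting the remaining vinylogous tert-butyl ester.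

**Step 5**
Reactants: 6 (1Z,16Z)-2,16-dibromo-1,17-di-tert-butoxyheptadeca-1,16-diene; 10 3-methoxy-4-methylcyclobut-3-ene-1,2-dione; 14 3-tert-butoxy-4-methylcyclobut-3-ene-1,2-dione
Product: 16 4-[(1Z,16Z)-1,17-di-tert-butoxy-16-(2-tert-butoxy-1-hydroxy-3-methyl-4-oxocyclobut-2-en-1-yl)heptadeca-1,16-dien-2-yl]-4-hydroxy-3-methoxy-2-methylcyclobut-2-en-1-one, via dilithio reagent 15 (not isolated)
Conditions: t-BuLi (4.0 equiv), THF, −78 °C; then 10 and 14 (1.0 equiv each, added as a 1:1 solution), −78 °C; aq. NH4Cl; chromatography on Et3N-deactivated silica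
Reagents that add atoms: none
Why: Bromine–lithium exchange with retention gives the oxygen-chelated β-alkoxyvinyllithium 15, which adds to the more electrophilic ketone-type carbonyl of each dione (the one beside the alkoxy-bearing carbon, not the vinylogous-ester carbonyl beside C–Me); because the two termini react independently, the mixed adduct 16 is expected as the largest component of a near-statistical mixture with the two symmetrical bis-adducts, from which it is separated.

**Step 6**
Reactants: 16 the unsymmetrical bis(4-hydroxycyclobutenone)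
Product: 19 2-tert-butoxy-3-[13-(2,5-di-tert-butoxy-4-methyl-3,6-dioxocyclohexa-1,4-dien-1-yl)tridecyl]-5-methoxy-6-methylcyclohexa-2,5-diene-1,4-dione, via bis(dienylketene) 17 (not isolated), via bis(hydroquinone) 18 (not isolated)
Conditions: toluene (degassed), 110 °C, Ar; then Ag2O (4 equiv), Na2SO4, Et2O, rt
Reagents that add atoms: none
Why: On heating, each 4-hydroxycyclobutenone undergoes conrotatory 4π ring opening with the hydroxyl rotating outward, which places the 2-tert-butoxyvinyl arm cis to the new ketene in 17; thermal 6π electrocyclisation then joins the ketene carbon (the future carbonyl beside C–Me) to the tert-butoxy-bearing vinyl carbon, enolisation gives hydroquinone 18, and Ag2O dehydrogenates both hydroquinones. The closest known reaction type is the thermal ring expansion of 4-alkenyl-4-hydroxycyclobutenones to hydroquinones and quinones (the vinyl counterpart of the Moore cyclisation), here run twice in one molecule. Both six-membered rings close in the same mode, a disrotatory 6π electrocyclisation of a dienylketene. No stereocentre is created, since the two carbinol centres and both enol-ether geometries vanish on aromatisation. The step needs torquoselectivity (secured by the donor hydroxyl on the sp3 ring carbon), regiochemistry (fixed by the connectivity of 16, as only the vinyl β-carbon can reach the ketene carbon) and C–C closure in preference to lactonisation of the ketene by the enol hydroxyl (secured by the electron-rich, cis-disposed vinyl ether). The like polarity of the two carbons joined, an acyl carbon and an oxygen-bearing enol-ether carbon, is no obstacle because the bond forms pericyclically.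

**Step 7**
Reactants: 19 the tri-tert-butyl bis-quinone
Product: 20 2-hydroxy-3-[13-(2,5-dihydroxy-4-methyl-3,6-dioxocyclohexa-1,4-dien-1-yl)tridecyl]-5-methoxy-6-methylcyclohexa-2,5-diene-1,4-dione (target)
Conditions: CF3CO2H/CH2Cl2 (1:4), 0 °C to rt
Reagents that add atoms: none
Why: Trifluoroacetic acid cleaves the three quinonyl tert-butyl ethers (vinylogous tert-butyl esters) by loss of the tert-butyl cation as isobutene, whereas the vinylogous methyl ester of ring A cannot ionise and survives, so the target should result directly.

**Compound list**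
1 | 1,11-dibromoundecane | BrCCCCCCCCCCCBr | starting material
2 | allyl tert-butyl ether (3-tert-butoxyprop-1-ene) | C=CCOC(C)(C)C | starting material
3 | (1-tert-butoxyprop-2-en-1-yl)lithium, γ-reactive oxyallyl anion (not isolated) | C=CC([Li])OC(C)(C)C | intermediate
4 | (1Z,16Z)-1,17-di-tert-butoxyheptadeca-1,16-diene | CC(C)(C)O/C=C\CCCCCCCCCCCCC/C=C\OC(C)(C)C | intermediate
5 | 1,2,16,17-tetrabromo-1,17-di-tert-butoxyheptadecane, diastereomer mixture (not isolated) | CC(C)(C)OC(Br)C(Br)CCCCCCCCCCCCCC(Br)C(Br)OC(C)(C)C | intermediate
6 | (1Z,16Z)-2,16-dibromo-1,17-di-tert-butoxyheptadeca-1,16-diene (Br cis to OtBu) | CC(C)(C)O/C=C(\Br)CCCCCCCCCCCCC/C(Br)=C/OC(C)(C)C | intermediate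
7 | dimethyl squarate (3,4-dimethoxycyclobut-3-ene-1,2-dione) | COC1=C(OC)C(=O)C1=O | starting material
8 | lithium 2,3-dimethoxy-1-methyl-4-oxocyclobut-2-en-1-olate (not isolated) | COC1=C(OC)C(C)(O[Li])C1=O | intermediate
9 | 2,3-dimethoxy-1-methyl-4-oxocyclobut-2-en-1-yl trifluoroacetate (not isolated) | COC1=C(OC)C(C)(OC(=O)C(F)(F)F)C1=O | intermediate
10 | 3-methoxy-4-methylcyclobut-3-ene-1,2-dione | COC1=C(C)C(=O)C1=O | intermediate
11 | di-tert-butyl squarate (3,4-di-tert-butoxycyclobut-3-ene-1,2-dione) | CC(C)(C)OC1=C(OC(C)(C)C)C(=O)C1=O | starting material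
12 | lithium 2,3-di-tert-butoxy-1-methyl-4-oxocyclobut-2-en-1-olate (not isolated) | CC(C)(C)OC1=C(OC(C)(C)C)C(C)(O[Li])C1=O | intermediate
13 | 2,3-di-tert-butoxy-1-methyl-4-oxocyclobut-2-en-1-yl trifluoroacetate (not isolated) | CC(C)(C)OC1=C(OC(C)(C)C)C(C)(OC(=O)C(F)(F)F)C1=O | intermediate
14 | 3-tert-butoxy-4-methylcyclobut-3-ene-1,2-dione | CC(C)(C)OC1=C(C)C(=O)C1=O | intermediate
15 | (1E,16E)-(1,17-di-tert-butoxyheptadeca-1,16-diene-2,16-diyl)dilithium, Li cis to OtBu at both ends (not isolated) | CC(C)(C)O/C=C(\[Li])CCCCCCCCCCCCC/C([Li])=C/OC(C)(C)C | intermediate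
16 | 4-[(1Z,16Z)-1,17-di-tert-butoxy-16-(2-tert-butoxy-1-hydroxy-3-methyl-4-oxocyclobut-2-en-1-yl)heptadeca-1,16-dien-2-yl]-4-hydroxy-3-methoxy-2-methylcyclobut-2-en-1-one, carbinol diastereomer mixture | CC(C)(C)O/C=C(/CCCCCCCCCCCCC/C(=C/OC(C)(C)C)C1(O)C(=O)C(C)=C1OC(C)(C)C)C2(O)C(=O)C(C)=C2OC | intermediate
17 | bis(dienylketene) from twofold ring opening of 16, each 2-tert-butoxyvinyl arm cis to its ketene (not isolated) | CC(C)(C)O/C=C(/CCCCCCCCCCCCC/C(=C/OC(C)(C)C)/C(O)=C(OC(C)(C)C)\C(C)=C=O)\C(O)=C(OC)/C(C)=C=O | intermediate
18 | 2-tert-butoxy-3-[13-(2,5-di-tert-butoxy-3,6-dihydroxy-4-methylphenyl)tridecyl]-5-methoxy-6-methylbenzene-1,4-diol (not isolated) | COc1c(C)c(O)c(OC(C)(C)C)c(CCCCCCCCCCCCCc2c(OC(C)(C)C)c(O)c(C)c(OC(C)(C)C)c2O)c1O | intermediate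
19 | 2-tert-butoxy-3-[13-(2,5-di-tert-butoxy-4-methyl-3,6-dioxocyclohexa-1,4-dien-1-yl)tridecyl]-5-methoxy-6-methylcyclohexa-2,5-diene-1,4-dione | COC1=C(C)C(=O)C(OC(C)(C)C)=C(CCCCCCCCCCCCCC2=C(OC(C)(C)C)C(=O)C(C)=C(OC(C)(C)C)C2=O)C1=O | intermediate
20 | 2-hydroxy-3-[13-(2,5-dihydroxy-4-methyl-3,6-dioxocyclohexa-1,4-dien-1-yl)tridecyl]-5-methoxy-6-methylcyclohexa-2,5-diene-1,4-dione | COC1=C(C)C(=O)C(O)=C(CCCCCCCCCCCCCC2=C(O)C(=O)C(C)=C(O)C2=O)C1=O | target

**Step count and risks**
Total step count: 7. Longest linear sequence: 5 (steps 1, 2, 5, 6, 7).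

Steps most likely to fail:

1. Step 5. The two diones are distributed at random over two equivalent vinyllithium termini, so at best half of 6 can end up in 16. The three bis-adducts, each a diastereomer mixture, may also co-elute, and warming of 15 invites β-elimination of LiOtBu. Fallback (differentiation postponed to the end; the statistical ceiling remains, but the components then differ in acidity): setting out from 6 by way of 15, dione 10 alone (2 equiv) is added to give the symmetrical bis-adduct F1. Heating in toluene gives the symmetrical bis(hydroquinone) F2, which Ag2O oxidises to the symmetrical bis-quinone F3. CF3CO2H cleaves both tert-butyl ethers to give the bis(2-hydroxy-5-methoxyquinone) F4. Saponification of one vinylogous methyl ester (aqueous NaOH/dioxane, 60 °C, under argon, stopped near half conversion, then HCl) should give 20. The product differs from recovered F4 and from the doubly hydrolysed material by one acidic hydroxyl each, which should allow reversed-phase separation, and F4 is recycled. The fallback rejoins the route at 20.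

2. Step 6. If a hydroxyl rotates inward during ring opening, the ketene is trapped as a butenolide instead of closing onto the vinyl ether. The vinylogous tert-butyl ester of the ring B half may also lose isobutene before ring opening. Loss of tert-butyl after ring closure is harmless, because these groups fall in step 7 anyway. Fallback (silyl ether series): setting out from 16, Me3SiCl/imidazole gives the bis(trimethylsilyl ether) F5, in which the silyloxy group rotates outward more reliably and no free hydroxyl can add to the ketene. Thermolysis (toluene, 100 °C) gives the bis(4-trimethylsilyloxyphenol) F6, and Bu4NF/AcOH releases 18, where the fallback rejoins the route before the Ag2O oxidation.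

3. Step 2. Ionisation of the α-bromo ether in 5 can expel the tert-butyl cation (dealkylation to the α-bromo aldehyde) before the base removes HBr, and excess base can over-eliminate to the ynol ether. Fallback (no α-bromo ether, no HBr): setting out from 4, N-bromosuccinimide in methanol (2,6-lutidine, −20 °C) gives the bis(α-bromo methyl tert-butyl acetal) F7. Me3SiOTf/iPr2NEt then removes methanol from each mixed acetal (silylation of the less hindered methoxy group, deprotonation of the oxocarbenium ion at the bromine-bearing carbon) and the fallback rejoins the route at 6.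

**Further compounds**
F1 | step 5 | 4,4'-[(1Z,16Z)-1,17-di-tert-butoxyheptadeca-1,16-diene-2,16-diyl]bis(4-hydroxy-3-methoxy-2-methylcyclobut-2-en-1-one) | CC(C)(C)O/C=C(/CCCCCCCCCCCCC/C(=C/OC(C)(C)C)C1(O)C(=O)C(C)=C1OC)C2(O)C(=O)C(C)=C2OC
F2 | step 5 | 3,3'-(tridecane-1,13-diyl)bis(2-tert-butoxy-5-methoxy-6-methylbenzene-1,4-diol) | COc1c(C)c(O)c(OC(C)(C)C)c(CCCCCCCCCCCCCc2c(OC(C)(C)C)c(O)c(C)c(OC)c2O)c1O
F3 | step 5 | 3,3'-(tridecane-1,13-diyl)bis(2-tert-butoxy-5-methoxy-6-methylcyclohexa-2,5-diene-1,4-dione) | COC1=C(C)C(=O)C(OC(C)(C)C)=C(CCCCCCCCCCCCCC2=C(OC(C)(C)C)C(=O)C(C)=C(OC)C2=O)C1=O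
F4 | step 5 | 3,3'-(tridecane-1,13-diyl)bis(2-hydroxy-5-methoxy-6-methylcyclohexa-2,5-diene-1,4-dione) | COC1=C(C)C(=O)C(O)=C(CCCCCCCCCCCCCC2=C(O)C(=O)C(C)=C(OC)C2=O)C1=O
F5 | step 6 | bis(trimethylsilyl ether) of 16 (both tertiary hydroxyls silylated) | CC(C)(C)O/C=C(/CCCCCCCCCCCCC/C(=C/OC(C)(C)C)C1(O[Si](C)(C)C)C(=O)C(C)=C1OC(C)(C)C)C2(O[Si](C)(C)C)C(=O)C(C)=C2OC
F6 | step 6 | 2-tert-butoxy-3-[13-(2,5-di-tert-butoxy-3-hydroxy-4-methyl-6-trimethylsilyloxyphenyl)tridecyl]-5-methoxy-6-methyl-4-trimethylsilyloxyphenol | COc1c(C)c(O)c(OC(C)(C)C)c(CCCCCCCCCCCCCc2c(OC(C)(C)C)c(O)c(C)c(OC(C)(C)C)c2O[Si](C)(C)C)c1O[Si](C)(C)C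
F7 | step 2 | 2,16-dibromo-1,17-di-tert-butoxy-1,17-dimethoxyheptadecane (diastereomer mixture) | CC(C)(C)OC(OC)C(Br)CCCCCCCCCCCCCC(Br)C(OC)OC(C)(C)C
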